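Begin from the neighbour of the dosed flask: the north-east batch takes the same charge in one portion, so any gain in the south-east flask, a semi-batch under starved feed, has to come from timing.

| flask | substrate | free catalyst | impurity | remark | time |
|---|---|---|---|---|---|
| north-west | 0.10 M | 10 mol% | 5.1 mM | one stirred flow tank at steady state, fed with the mixture as stated, mean residence time 300 s |  |
| east | 0.10 M | 10 mol% | 5.1 mM | a single well-mixed tank run continuously and read at steady state, 30 s in it on average |  |
| north-east | 0.10 M | 10 mol% | 5.1 mM | a closed flask charged with all of it at once and left for 30 s | 30 s |
| south-east | 0.10 M (fed, over 24.0 s) | 10 mol% | 5.1 mM | a stirred flask in which substrate is dosed at a steady rate over 24.0 s without added volume, worked up at 30 s | 30 s |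

    isomer of the product A + free catalyst ⇌ isomer of the product B + free catalyst, rate k1*[free catalyst]*[isomer of the product A] forward; the back reaction follows from the equilibrium constant (K1 = 0.424, k1 = 12.3 M⁻¹ s⁻¹)
    target ⇌ isomer of the product A (K2 = 0.765, k2 = 0.00963 s⁻¹)
    substrate → uncatalysed product (k3 = 0.131 s⁻¹)
    substrate ⇌ target (K4 = 1.1, k4 = 0.0405 s⁻¹)
    isomer of the product B ⇌ substrate (k5 = 0.0312 s⁻¹)
    free catalyst + impurity → spent catalyst (k6 = 787 M⁻¹ s⁻¹)

- the stated concentrations are those of everything mixed, before any reaction; amounts are the same in each set-up
- the feed brings no volume worth counting
- run time (north-east): 30 s

1. the set-up with the highest amount of target at the outlet or at the end, in percent of the substrate put in ("none" if the first two lie within 2 percentage points) (north-west / east / north-east / south-east / none)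
2. amount of target at the outlet or at the end, in percent of the substrate put in, north-west
3. amount of target at the outlet or at the end, in percent of the substrate put in, east
4. amount of target at the outlet or at the end, in percent of the substrate put in, north-east
5. amount of target at the outlet or at the end, in percent of the substrate put in, south-east

Define τ, the mean lifetime of substrate, as the reciprocal of the summed forward rate constants of its two faster exits, to uncatalysed product and to target: τ = 5.83 s. The selectivity s, the fraction of that flow going to target, is 23.6 %. Target drains by its own two exits, back to substrate and on to isomer of the product A, at d = 0.0464 s⁻¹, slower than substrate goes. Substrate also leaves for isomer of the product B at 0.0111 s⁻¹, slower than it leaves for target. Set that third exit and the isomers' return aside, and reckon substrate and target as two pools in two ways.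

First, replace the spread of formation times by its mean. In the north-east batch, target forms on average τ after the start, so at work-up its mean age is 24.2 s, and s·exp(−d·age) gives 7.69 %. In the south-east flask, dosing is steady, so substrate arrives on average at mid-dose, and since τ is shorter than the dosing time, take it to react τ later. The mean age falls to 12.2 s and the estimate rises to 13.4 %.

Second, integrate the same two pools exactly. The north-east batch gives 7.85 %, so the two ways lie 0.16 percentage points apart there, which tests the averaging step, since both use the same constants. The south-east flask gives 12.0 %, so they part by 1.4 points. The mean cheats in the south-east flask: it counts the whole charge as reacted, yet the same integration leaves 8.54 % of it as substrate at work-up. Scale the mean by what has reacted and it comes to 12.3 %. Commit to the integrated pair. This reckoning stops at these two flasks.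

The forecast names south-east, with 2.3 % for north-west, 9.3 % for east, 9.7 % for north-east and 13 % for south-east. Its ground is that “dosing comes out best because its later-fed substrate leaves the target near its peak at work-up”. Its north-east value stands above my 7.85 %, and its south-east value above my 12.0 %, but the order of the two flasks is the same.

The simulation names south-east, with 2.32 % for north-west, 9.33 % for east, 9.71 % for north-east and 12.7 % for south-east. Substrate in the south-east flask reaches a highest reading of 24.7 mM, and the feed rate times τ gives a plateau of 24.3 mM. In the east tank, dividing the feed concentration by one plus the ratio of mean stay to τ gives 16.3 mM, and the substrate there reads 17.3 mM.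

The constants stand for no real mixture; the run is a simulation.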